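The bond on which the route rests is C2–C3 of quinone ring B. C1 and C2 are read as the two carbons of an alkyne that joins C8a of ring A to C8' of the chromone, and C3 and C4 as an acetyl group on C4a, so both aryl halves descend from one symmetric acetophenone. In one operation, a gold-catalysed hydration of the alkyne assisted by the acetyl oxygen, followed by an acid aldol condensation, forms C2–C3, closes ring B as a 1-naphthol and places its oxygen on C4, without base. The precursor is a diarylalkyne: 2-acetyl-3-methoxy-5-methylphenyl–C≡C–(C8') of benzyl 7-methyl-4-oxochromene-5-carboxylate.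

Key step: step 9

Remarks on the chemistry:
- Unprimed locants (C1–C8a) refer to the naphthalene/naphthoquinone half, primed locants to the chromone.
- Compound 1 is taken to be purchasable.
- The target SMILES carries no stereodescriptor, so the C2–C8' axis is treated as freely rotating and no stereocontrol is planned.

Step 1
Reactants: 1 1-(2,6-dihydroxy-4-methylphenyl)ethanone
Product: 2 2-acetyl-3-hydroxy-5-methylphenyl trifluoromethanesulfonate
Conditions: Tf2O (1.05 equiv), pyridine, CH2Cl2, −40 → 0 °C
Reagents that add atoms: trifluoromethanesulfonic anhydride, O=S(=O)(OS(=O)(=O)C(F)(F)F)C(F)(F)F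
Why: Phenol O-sulfonylation of a symmetric diol: both hydroxyls are equivalent, so only one monotriflate can form, and after the first sulfonylation the remaining hydroxyl is tied up in a hydrogen bond to the acetyl oxygen on a ring made electron-poor by the triflate, which holds back a second sulfonylation; the same monotriflate feeds both halves.

Step 2
Reactants: 2 2-acetyl-3-hydroxy-5-methylphenyl trifluoromethanesulfonate
Product: 3 2-acetyl-3-methoxy-5-methylphenyl trifluoromethanesulfonate
Conditions: MeI, K2CO3, acetone, 45 °C
Reagents that add atoms: iodomethane, CI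
Why: Williamson O-methylation of the chelated phenol with a weak base that leaves the aryl triflate and the acetyl group alone; the ether will later keep ring A from being oxidised and so steer the quinone into ring B.

Step 3
Reactants: 3 2-acetyl-3-methoxy-5-methylphenyl trifluoromethanesulfonate; 4 trimethylsilylacetylene
Product: 5 1-{2-methoxy-4-methyl-6-[(trimethylsilyl)ethynyl]phenyl}ethanone
Conditions: PdCl2(PPh3)2 (5 mol%), CuI (10 mol%), Et3N, DMF, 70 °C
Reagents that add atoms: none
Why: Sonogashira coupling of an aryl triflate, whose oxidative addition to zerovalent palladium is helped by the ortho acetyl group; the silyl cap prevents double arylation of acetylene and the reagent supplies C1 and C2 of ring B.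

Step 4
Reactants: 5 1-{2-methoxy-4-methyl-6-[(trimethylsilyl)ethynyl]phenyl}ethanone
Product: 6 1-(2-ethynyl-6-methoxy-4-methylphenyl)ethanone
Conditions: K2CO3 (0.2 equiv), MeOH, rt
Reagents that add atoms: none
Why: Base-catalysed protodesilylation (methanolysis of the C(sp)–Si bond); the alkyne is unmasked on the ring A half so that methoxide never meets the base-labile 2,3-unsubstituted pyranone.

Step 5
Reactants: 2 2-acetyl-3-hydroxy-5-methylphenyl trifluoromethanesulfonate
Product: 7 benzyl 2-acetyl-3-hydroxy-5-methylbenzoate
Conditions: CO (1 atm), BnOH (5 equiv), Pd(OAc)2 (5 mol%), dppp (6 mol%), Et3N, DMF, 70 °C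
Reagents that add atoms: carbon monoxide, [C-]#[O+]; benzyl alcohol, OCc1ccccc1
Why: Palladium-catalysed alkoxycarbonylation of an aryl triflate (oxidative addition, CO insertion, alcoholysis of the acylpalladium by excess benzyl alcohol); the hydrogen-bonded phenol is a poor nucleophile and needs no protection, and the benzyl ester is chosen because it can be removed at the end without hydroxide.

Step 6
Reactants: 7 benzyl 2-acetyl-3-hydroxy-5-methylbenzoate
Product: 8 benzyl 2-acetyl-3-hydroxy-4-iodo-5-methylbenzoate
Conditions: N-iodosuccinimide (1.05 equiv), CF3CO2H (0.3 equiv), MeCN, 0 °C → rt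
Reagents that add atoms: N-iodosuccinimide, O=C1CCC(=O)N1I
Why: Electrophilic aromatic iodination ortho to the chelated hydroxyl: C4 lies between OH and CH3, whereas the only other free position, C6, is wedged between CH3 and the ester and is ortho to that acceptor, and bond fixation in the hydrogen-bonded o-hydroxyaryl ketone favours the carbon next to the OH; the halogen is introduced before the pyranone is closed because this hydroxyl becomes O1', which places iodine at C8' by construction, whereas a free 5'-hydroxychromone would be expected to react next to its own chelated hydroxyl at C6' (the position should be checked by HMBC from the remaining aromatic proton to the ester carbonyl).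

Step 7
Reactants: 8 benzyl 2-acetyl-3-hydroxy-4-iodo-5-methylbenzoate; 9 N,N-dimethylformamide dimethyl acetal
Product: 11 benzyl 8-iodo-7-methyl-4-oxo-4H-chromene-5-carboxylate, via enaminone 10 (not isolated)
Conditions: DMF-DMA (3 equiv), toluene, 90 °C; then conc. HCl, CH2Cl2, rt
Reagents that add atoms: none
Why: Enaminone chromone synthesis: condensation of the acetyl CH3 with the amide acetal gives the (E)-enaminone, and acid then drives intramolecular oxa-Michael addition of the single phenol followed by loss of dimethylamine (addition–elimination), so the pyranone can only close through the oxygen that is ortho to iodine.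

Step 8
Reactants: 11 benzyl 8-iodo-7-methyl-4-oxo-4H-chromene-5-carboxylate; 6 1-(2-ethynyl-6-methoxy-4-methylphenyl)ethanone
Product: 12 benzyl 8-[(2-acetyl-3-methoxy-5-methylphenyl)ethynyl]-7-methyl-4-oxo-4H-chromene-5-carboxylate
Conditions: PdCl2(PPh3)2 (3 mol%), CuI (6 mol%), Et3N, THF (degassed), rt → 40 °C
Reagents that add atoms: none
Why: Sonogashira coupling of an electron-poor aryl iodide under mild conditions with a tertiary amine base, which does not add to C2' of the pyranone as a secondary amine would; the new C2–C8' bond completes the diarylalkyne without any protecting-group step on the chromone half.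

Step 9
Reactants: 12 benzyl 8-[(2-acetyl-3-methoxy-5-methylphenyl)ethynyl]-7-methyl-4-oxo-4H-chromene-5-carboxylate
Product: 14 benzyl 8-(4-hydroxy-5-methoxy-7-methylnaphthalen-2-yl)-7-methyl-4-oxo-4H-chromene-5-carboxylate, via 1,5-diketone 13 (not isolated)
Conditions: Ph3PAuNTf2 (5 mol%), H2O (3 equiv), ClCH2CH2Cl, 60 °C; then TsOH·H2O (30 mol%), 80 °C
Reagents that add atoms: water, O
Why: Ph3PAuNTf2 activates the alkyne and the acetyl oxygen attacks C2 in a 6-endo-dig closure, giving after protodeauration a transient 2-benzopyrylium ion; water adds at its oxocarbenium carbon C4 and ring opening gives 1,5-diketone 13 with the new ketone on C2 and a CH2 at C1. TsOH then catalyses a 6-(enolexo)-exo-trig aldol condensation in which the acetyl enol carbon C3 attacks the C2 carbonyl, forming C2–C3 and closing ring B, and loss of water with tautomerisation gives the 1-naphthol; the naphthol oxygen thus comes from water while the original carbonyl oxygen leaves as water, so the step is a net isomerisation. The closest known reaction types are the carbonyl-assisted hydration of 2-alkynylaryl ketones and the acid-mediated benzannulation of 2-alkynylacetophenones to 3-substituted 1-naphthols. No stereocentre is formed. The selectivity needed is 6-endo over 5-exo oxygen attack, secured by the aromatic pyrylium outcome and by the C8' aryl group, whose ortho ring oxygen O1' stabilises positive charge on C2; the carbon–carbon closure itself is unambiguous because the only other enol/carbonyl pairing (C1 onto C4) would make a four-membered ring. The medium contains no base, so the pyranone and the benzyl ester should survive, and diketone and pyrylium ion can equilibrate under acid while aromatisation drains both to 14.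

Step 10
Reactants: 14 benzyl 8-(4-hydroxy-5-methoxy-7-methylnaphthalen-2-yl)-7-methyl-4-oxo-4H-chromene-5-carboxylate
Product: 15 benzyl 8-(5-methoxy-7-methyl-1,4-dioxo-1,4-dihydronaphthalen-2-yl)-7-methyl-4-oxo-4H-chromene-5-carboxylate
Conditions: PhI(OCOCF3)2 (2.2 equiv), MeCN/H2O (2:1), 0 °C
Reagents that add atoms: water, O
Why: Hypervalent-iodine oxidation of a phenol to a para-quinone: the naphthol oxygen binds trivalent iodine, water attacks the free para position C1 and a second equivalent of oxidant takes the resulting hydroquinone to the quinone; the C5 methyl ether keeps ring A from reacting and C3 is only ortho, so the 1,4-dione should form in ring B with C1=O next to the aryl-bearing C2.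

Step 11
Reactants: 15 benzyl 8-(5-methoxy-7-methyl-1,4-dioxo-1,4-dihydronaphthalen-2-yl)-7-methyl-4-oxo-4H-chromene-5-carboxylate
Product: 16 8-(5-hydroxy-7-methyl-1,4-dioxo-1,4-dihydronaphthalen-2-yl)-7-methyl-4-oxo-4H-chromene-5-carboxylic acid
Conditions: BBr3 (6 equiv), CH2Cl2, −78 → 0 °C; then H2O
Reagents that add atoms: none
Why: Lewis-acid dealkylation: boron chelated between the C4 carbonyl and the C5 oxygen cleaves the peri methyl ether, and the benzyl ester is cleaved by bromide at the benzylic carbon at low temperature, so both protecting groups leave in one acidic operation and neither the quinone nor the pyranone meets hydroxide.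

Compound list
1 | 1-(2,6-dihydroxy-4-methylphenyl)ethanone | CC(=O)c1c(O)cc(C)cc1O | starting material
2 | 2-acetyl-3-hydroxy-5-methylphenyl trifluoromethanesulfonate | CC(=O)c1c(O)cc(C)cc1OS(=O)(=O)C(F)(F)F | intermediate
3 | 2-acetyl-3-methoxy-5-methylphenyl trifluoromethanesulfonate | CC(=O)c1c(OC)cc(C)cc1OS(=O)(=O)C(F)(F)F | intermediate
4 | trimethylsilylacetylene | C#C[Si](C)(C)C | starting material
5 | 1-{2-methoxy-4-methyl-6-[(trimethylsilyl)ethynyl]phenyl}ethanone | CC(=O)c1c(OC)cc(C)cc1C#C[Si](C)(C)C | intermediate
6 | 1-(2-ethynyl-6-methoxy-4-methylphenyl)ethanone | CC(=O)c1c(OC)cc(C)cc1C#C | intermediate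
7 | benzyl 2-acetyl-3-hydroxy-5-methylbenzoate | CC(=O)c1c(O)cc(C)cc1C(=O)OCc1ccccc1 | intermediate
8 | benzyl 2-acetyl-3-hydroxy-4-iodo-5-methylbenzoate | CC(=O)c1c(O)c(I)c(C)cc1C(=O)OCc1ccccc1 | intermediate
9 | N,N-dimethylformamide dimethyl acetal | COC(OC)N(C)C | starting material
10 | benzyl 2-[(2E)-3-(dimethylamino)prop-2-enoyl]-3-hydroxy-4-iodo-5-methylbenzoate | CN(C)/C=C/C(=O)c1c(O)c(I)c(C)cc1C(=O)OCc1ccccc1 | intermediate
11 | benzyl 8-iodo-7-methyl-4-oxo-4H-chromene-5-carboxylate | Cc1cc(C(=O)OCc2ccccc2)c2c(=O)ccoc2c1I | intermediate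
12 | benzyl 8-[(2-acetyl-3-methoxy-5-methylphenyl)ethynyl]-7-methyl-4-oxo-4H-chromene-5-carboxylate | CC(=O)c1c(OC)cc(C)cc1C#Cc1c(C)cc(C(=O)OCc2ccccc2)c2c(=O)ccoc12 | intermediate
13 | benzyl 8-[(2-acetyl-3-methoxy-5-methylphenyl)acetyl]-7-methyl-4-oxo-4H-chromene-5-carboxylate | CC(=O)c1c(OC)cc(C)cc1CC(=O)c1c(C)cc(C(=O)OCc2ccccc2)c2c(=O)ccoc12 | intermediate
14 | benzyl 8-(4-hydroxy-5-methoxy-7-methylnaphthalen-2-yl)-7-methyl-4-oxo-4H-chromene-5-carboxylate | COc1cc(C)cc2cc(-c3c(C)cc(C(=O)OCc4ccccc4)c4c(=O)ccoc34)cc(O)c12 | intermediate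
15 | benzyl 8-(5-methoxy-7-methyl-1,4-dioxo-1,4-dihydronaphthalen-2-yl)-7-methyl-4-oxo-4H-chromene-5-carboxylate | COc1cc(C)cc2c1C(=O)C=C(c1c(C)cc(C(=O)OCc3ccccc3)c3c(=O)ccoc13)C2=O | intermediate
16 | 8-(5-hydroxy-7-methyl-1,4-dioxo-1,4-dihydronaphthalen-2-yl)-7-methyl-4-oxo-4H-chromene-5-carboxylic acid | Cc1cc(O)c2c(c1)C(=O)C(c1c(C)cc(C(=O)O)c3c(=O)ccoc13)=CC2=O | target

Total step count: 11
Longest linear sequence: 8 steps (1, 5, 6, 7, 8, 9, 10, 11; the ring A branch 1, 2, 3, 4, 8, 9, 10, 11 is equally long)

Steps most likely to fail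

Step 9 (key step). The acetyl oxygen may attack C1 instead of C2 (5-exo-dig), which after hydration would put the ketone on C1 and lead by aldol closure to an indenone. Alternatively, the sequence may stall at the diketone because the C2 carbonyl is flanked by the C7' methyl group and O1'. The fallback sets out from 12 and makes the enol carbon the first nucleophile. Silylation (TBSOTf, Et3N, CH2Cl2, 0 °C) should give benzyl 8-[(2-{1-[(tert-butyldimethylsilyl)oxy]ethenyl}-3-methoxy-5-methylphenyl)ethynyl]-7-methyl-4-oxo-4H-chromene-5-carboxylate F1. PtCl2 (10 mol%) in toluene at 80 °C should then bring about the known 6-endo-dig cycloisomerisation of an o-alkynylaryl silyl enol ether, with C3 attacking C2, to give benzyl 8-{4-[(tert-butyldimethylsilyl)oxy]-5-methoxy-7-methylnaphthalen-2-yl}-7-methyl-4-oxo-4H-chromene-5-carboxylate F2. HF·pyridine in THF removes the silyl group and the route is rejoined at 14.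

Step 6. Iodination may occur para instead of ortho to the hydroxyl (at C6 of 7), which would carry the halogen to C6' of the chromone, or a second iodination may follow. The fallback sets out from 1 and relies on a different directing element: a 5'-methoxy group on a preformed chromone, which should send the electrophile to the para position C8'.
- Monomethylation of 1 (Me2SO4, K2CO3, acetone) gives 1-(2-hydroxy-6-methoxy-4-methylphenyl)ethanone F3.
- DMF-DMA converts it into (2E)-3-(dimethylamino)-1-(2-hydroxy-6-methoxy-4-methylphenyl)prop-2-en-1-one F4, and HCl closes this to 5-methoxy-7-methyl-4H-chromen-4-one F5.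
- Iodination (N-iodosuccinimide, CF3CO2H, MeCN) gives 8-iodo-5-methoxy-7-methyl-4H-chromen-4-one F6.
- BCl3 (CH2Cl2, −78 → 0 °C) cleaves the ether chelated to the C4' carbonyl to give 5-hydroxy-8-iodo-7-methyl-4H-chromen-4-one F7.
- Sonogashira coupling with 6 under the conditions of step 8 gives 8-[(2-acetyl-3-methoxy-5-methylphenyl)ethynyl]-5-hydroxy-7-methyl-4H-chromen-4-one F8.
- Tf2O/pyridine gives 8-[(2-acetyl-3-methoxy-5-methylphenyl)ethynyl]-7-methyl-4-oxo-4H-chromen-5-yl trifluoromethanesulfonate F9.
- Benzyloxycarbonylation under the conditions of step 5 rejoins the route at 12.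

Step 11. Bromide or HBr may add to the Lewis-acid-activated C2=C3 bond of the quinone, or the ester may be cleaved only partly under conditions mild enough to spare the quinone. The fallback sets out from 14 and stages the deprotection so that the ester is removed before the quinone exists and the quinone meets only BCl3. Hydrogenolysis (H2 1 atm, Pd/C, EtOAc, rt, stopped after one equivalent, the benzyl C–O bond being cleaved faster than the pyranone double bond is reduced) gives 8-(4-hydroxy-5-methoxy-7-methylnaphthalen-2-yl)-7-methyl-4-oxo-4H-chromene-5-carboxylic acid F10. Oxidation as in step 10 gives 8-(5-methoxy-7-methyl-1,4-dioxo-1,4-dihydronaphthalen-2-yl)-7-methyl-4-oxo-4H-chromene-5-carboxylic acid F11. BCl3 (CH2Cl2, −78 → 0 °C) then removes only the chelated peri methyl ether and arrives at 16.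

Further compounds
F1 | step 9 | benzyl 8-[(2-{1-[(tert-butyldimethylsilyl)oxy]ethenyl}-3-methoxy-5-methylphenyl)ethynyl]-7-methyl-4-oxo-4H-chromene-5-carboxylate | C=C(O[Si](C)(C)C(C)(C)C)c1c(OC)cc(C)cc1C#Cc1c(C)cc(C(=O)OCc2ccccc2)c2c(=O)ccoc12
F2 | step 9 | benzyl 8-{4-[(tert-butyldimethylsilyl)oxy]-5-methoxy-7-methylnaphthalen-2-yl}-7-methyl-4-oxo-4H-chromene-5-carboxylate | COc1cc(C)cc2cc(-c3c(C)cc(C(=O)OCc4ccccc4)c4c(=O)ccoc34)cc(O[Si](C)(C)C(C)(C)C)c12
F3 | step 6 | 1-(2-hydroxy-6-methoxy-4-methylphenyl)ethanone | CC(=O)c1c(O)cc(C)cc1OC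
F4 | step 6 | (2E)-3-(dimethylamino)-1-(2-hydroxy-6-methoxy-4-methylphenyl)prop-2-en-1-one | CN(C)/C=C/C(=O)c1c(O)cc(C)cc1OC
F5 | step 6 | 5-methoxy-7-methyl-4H-chromen-4-one | COc1cc(C)cc2occc(=O)c12
F6 | step 6 | 8-iodo-5-methoxy-7-methyl-4H-chromen-4-one | COc1cc(C)c(I)c2occc(=O)c12
F7 | step 6 | 5-hydroxy-8-iodo-7-methyl-4H-chromen-4-one | Cc1cc(O)c2c(=O)ccoc2c1I
F8 | step 6 | 8-[(2-acetyl-3-methoxy-5-methylphenyl)ethynyl]-5-hydroxy-7-methyl-4H-chromen-4-one | CC(=O)c1c(OC)cc(C)cc1C#Cc1c(C)cc(O)c2c(=O)ccoc12
F9 | step 6 | 8-[(2-acetyl-3-methoxy-5-methylphenyl)ethynyl]-7-methyl-4-oxo-4H-chromen-5-yl trifluoromethanesulfonate | CC(=O)c1c(OC)cc(C)cc1C#Cc1c(C)cc(OS(=O)(=O)C(F)(F)F)c2c(=O)ccoc12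
F10 | step 11 | 8-(4-hydroxy-5-methoxy-7-methylnaphthalen-2-yl)-7-methyl-4-oxo-4H-chromene-5-carboxylic acid | COc1cc(C)cc2cc(-c3c(C)cc(C(=O)O)c4c(=O)ccoc34)cc(O)c12
F11 | step 11 | 8-(5-methoxy-7-methyl-1,4-dioxo-1,4-dihydronaphthalen-2-yl)-7-methyl-4-oxo-4H-chromene-5-carboxylic acid | COc1cc(C)cc2c1C(=O)C=C(c1c(C)cc(C(=O)O)c3c(=O)ccoc13)C2=O
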